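The plan cuts the bond between the exocyclic methine carbon on C5 of the butenolide (tetronic acid) ring and C5 of the dihydrobenzofuran. Butenolide C5 carries both ring oxygen O1 and enol carbon C4. Ring plus alkene is therefore the retron of an acyclic captodative alkene, a methyl 2-(arylacetoxy)acrylate. In one operation, Mizoroki–Heck arylation of its CH2 terminus by the enantiopure 5-bromodihydrobenzofuran sets the Z-arylidene unit, and LiHMDS then closes the ring O1–C2–C3–C4–C5 by Dieckmann condensation. The precursor holds no butenolide at all. It is the open enol ester of MOM-protected 4-prenylhomogentisic acid with methyl pyruvate.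

Key step: step 9

Assumption: the tetronic acid is drawn as its 4-hydroxy tautomer, as in the target string, and compound 10 and the L-fructose-derived enantiomer of the Shi ketone are taken as purchasable.

Step 1
Reactants: 1 2,5-dibromobenzene-1,4-diol
Product: 2 1,4-dibromo-2,5-bis(methoxymethoxy)benzene
Conditions: NaH, MOMCl, DMF, 0 °C to rt
Reagents that add atoms: chloromethyl methyl ether (MOMCl), COCCl
Why: Williamson-type O-alkylation of the bis-phenoxide installs acetal protection that is stable to base and organolithium reagents, and the symmetric product makes the next desymmetrisation regiochemically unambiguous.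

Step 2
Reactants: 2 1,4-dibromo-2,5-bis(methoxymethoxy)benzene; 3 prenyl bromide (1-bromo-3-methylbut-2-ene)
Product: 5 1-bromo-2,5-bis(methoxymethoxy)-4-(3-methylbut-2-en-1-yl)benzene, via aryllithium 4 (not isolated)
Conditions: n-BuLi (1.0 equiv), THF, −78 °C; then CuBr·SMe2 (10 mol %), 3, −78 °C to 0 °C
Reagents that add atoms: none
Why: Bromine–lithium exchange with one equivalent of n-BuLi stops at the monolithio stage because a second exchange would build a dianion, and the MOM-chelated aryllithium is allylated at the primary carbon of prenyl bromide in a copper-catalysed SN2 substitution.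

Step 3
Reactants: 5 1-bromo-2,5-bis(methoxymethoxy)-4-(3-methylbut-2-en-1-yl)benzene; 6 ethyl bromoacetate
Product: 9 [2,5-bis(methoxymethoxy)-4-(3-methylbut-2-en-1-yl)phenyl]acetic acid, via Reformatsky reagent 7 (not isolated), via ethyl arylacetate 8 (not isolated)
Conditions: Zn dust (TMSCl-activated), 6, THF, 40 °C; then 5, Pd2(dba)3 (1 mol %), XPhos (4 mol %), THF, 60 °C; then LiOH, H2O–MeOH, rt; 1 M HCl to pH 4, 0 °C
Reagents that add atoms: lithium hydroxide, [Li+].[OH-]
Why: Negishi-type α-arylation with a Reformatsky reagent couples electron-rich aryl bromides under XPhos-ligated palladium and tolerates the acetals and the alkene, and saponification of the unhindered ethyl ester in the same flask gives the acid.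

Step 4
Reactants: 9 [2,5-bis(methoxymethoxy)-4-(3-methylbut-2-en-1-yl)phenyl]acetic acid; 10 methyl 3-chloro-2-hydroxypropanoate (racemic)
Product: 12 methyl 2-({[2,5-bis(methoxymethoxy)-4-(3-methylbut-2-en-1-yl)phenyl]acetyl}oxy)prop-2-enoate, via chloro ester 11 (not isolated)
Conditions: EDC·HCl, DMAP (10 mol %), CH2Cl2, 0 °C to rt; then Et3N (3 equiv), 40 °C
Reagents that add atoms: none
Why: Steglich esterification of the secondary alcohol followed by amine-induced E1cB loss of HCl from the α-acyloxy-β-chloro ester gives the captodative acrylate, and the racemic stereocentre brought in by 10 is erased in the elimination.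

Step 5
Reactants: 13 4-bromophenol; 3 prenyl bromide
Product: 14 4-bromo-2-(3-methylbut-2-en-1-yl)phenol
Conditions: NaH (1.05 equiv), toluene, 0 °C to rt; then 3, rt
Reagents that add atoms: none
Why: ortho-C-allylation of a sodium phenoxide is favoured over O-alkylation for the tight ion pair in a non-polar solvent, and the bromine blocks the para position so that only the ortho carbon can be prenylated.

Step 6
Reactants: 14 4-bromo-2-(3-methylbut-2-en-1-yl)phenol
Product: 15 [4-bromo-2-(3-methylbut-2-en-1-yl)phenoxy](tert-butyl)dimethylsilane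
Conditions: TBSCl, imidazole, DMF, rt
Reagents that add atoms: tert-butyldimethylsilyl chloride (TBSCl), CC(C)(C)[Si](C)(C)Cl
Why: Imidazole-promoted silylation masks the phenol against oxidation and against premature epoxide opening in the next step.

Step 7
Reactants: 15 [4-bromo-2-(3-methylbut-2-en-1-yl)phenoxy](tert-butyl)dimethylsilane
Product: 16 (3S)-3-{[5-bromo-2-(tert-butyldimethylsilyloxy)phenyl]methyl}-2,2-dimethyloxirane
Conditions: ent-Shi ketone (1,2:4,5-di-O-isopropylidene-β-L-erythro-2,3-hexodiulo-2,6-pyranose, 30 mol %), Oxone (2KHSO5·KHSO4·K2SO4), K2CO3, Bu4NHSO4, MeCN–CH2(OMe)2, aq Na2B4O7/Na2(EDTA) buffer, pH 10.5, 0 °C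
Reagents that add atoms: potassium peroxymonosulfate (active component of Oxone), [K+].[O-]S(=O)(=O)OO
Why: In the Shi asymmetric epoxidation the chiral dioxirane formed from the ketone and KHSO5 transfers oxygen to the trisubstituted alkene through a spiro transition state, and the L-fructose-derived ketone (mirror image of the common D-fructose-derived one, which gives R epoxides from such alkenes) sets the S configuration at the secondary epoxide carbon.

Step 8
Reactants: 16 (3S)-3-{[5-bromo-2-(tert-butyldimethylsilyloxy)phenyl]methyl}-2,2-dimethyloxirane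
Product: 18 2-[(2R)-5-bromo-2,3-dihydro-1-benzofuran-2-yl]propan-2-ol, via epoxy phenol 17 (not isolated)
Conditions: TBAF, THF, 0 °C to rt; aqueous work-up
Reagents that add atoms: none
Why: Fluoride desilylation frees the phenoxide, which opens the epoxide by 5-exo-tet SN2 attack at the less substituted secondary carbon under basic conditions, so that clean inversion turns the S epoxide carbon into the R-configured C2 of the dihydrobenzofuran.

Step 9
Reactants: 12 methyl 2-({[2,5-bis(methoxymethoxy)-4-(3-methylbut-2-en-1-yl)phenyl]acetyl}oxy)prop-2-enoate; 18 2-[(2R)-5-bromo-2,3-dihydro-1-benzofuran-2-yl]propan-2-ol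
Product: 20 (5Z)-3-[2,5-bis(methoxymethoxy)-4-(3-methylbut-2-en-1-yl)phenyl]-4-hydroxy-5-({(2R)-2-(2-hydroxypropan-2-yl)-2,3-dihydro-1-benzofuran-5-yl}methylidene)furan-2(5H)-one, via Heck enol ester 19 (not isolated)
Conditions: Pd2(dba)3 (2.5 mol %), [HP(t-Bu)3]BF4 (10 mol %), Cy2NMe (1.3 equiv), BHT (trace), THF, 55 °C; then −78 °C, LiHMDS (4.5 equiv), to 0 °C; 1 M HCl quench, 0 °C
Reagents that add atoms: none
Why: Zerovalent palladium inserts into the C–Br bond of 18, the aryl group adds syn to the unsubstituted CH2 terminus of the captodative alkene of 12 (the only open position, so the regiochemistry is fixed), and syn β-hydride elimination from the new benzylic CH2 gives enol ester 19, which is a Mizoroki–Heck arylation of an α-acyloxyacrylate, the oxygen analogue of the dehydroamino ester synthesis. The Z geometry (aryl cis to the acyloxy oxygen, trans to CO2Me) follows from the elimination conformer that keeps the aryl group away from the ester, and it is also the thermodynamically preferred pulvinone geometry. LiHMDS then deprotonates the doubly activated ArCH2C(=O)O methylene, and the enolate closes the butenolide ring by a 5-exo-trig Dieckmann attack on the methyl ester, with loss of methoxide and irreversible formation of the lithium tetronate. No stereocentre is formed, and C2 of the dihydrobenzofuran lies far from every reacting centre and is not touched. Chemoselectivity rests on the inertness of the trisubstituted prenyl alkene to carbopalladation, on a non-nucleophilic base that spares the enol ester, and on extra base that covers the free tertiary alcohol and the ammonium salt of the coupling stage.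

Step 10
Reactants: 20 (5Z)-3-[2,5-bis(methoxymethoxy)-4-(3-methylbut-2-en-1-yl)phenyl]-4-hydroxy-5-({(2R)-2-(2-hydroxypropan-2-yl)-2,3-dihydro-1-benzofuran-5-yl}methylidene)furan-2(5H)-one
Product: 21 (5Z)-3-[2,5-dihydroxy-4-(3-methylbut-2-en-1-yl)phenyl]-4-hydroxy-5-({(2R)-2-(2-hydroxypropan-2-yl)-2,3-dihydro-1-benzofuran-5-yl}methylidene)furan-2(5H)-one (CNP0601419.1)
Conditions: HCl (1.25 M in MeOH), argon, 25 to 40 °C
Reagents that add atoms: none
Why: Acid-catalysed acetal exchange (methanolysis) cleaves aryl MOM ethers under conditions mild enough to spare the o-prenylphenol, the tertiary alcohol and the stereocentre, and the inert atmosphere protects the liberated hydroquinone.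

Compound list
1 | 2,5-dibromobenzene-1,4-diol | Oc1cc(Br)c(O)cc1Br | starting material
2 | 1,4-dibromo-2,5-bis(methoxymethoxy)benzene | COCOc1cc(Br)c(OCOC)cc1Br | intermediate
3 | prenyl bromide (1-bromo-3-methylbut-2-ene) | CC(C)=CCBr | starting material
4 | [4-bromo-2,5-bis(methoxymethoxy)phenyl]lithium | [Li]c1cc(OCOC)c(Br)cc1OCOC | intermediate
5 | 1-bromo-2,5-bis(methoxymethoxy)-4-(3-methylbut-2-en-1-yl)benzene | CC(C)=CCc1cc(OCOC)c(Br)cc1OCOC | intermediate
6 | ethyl bromoacetate | CCOC(=O)CBr | starting material
7 | (2-ethoxy-2-oxoethyl)zinc bromide | CCOC(=O)C[Zn]Br | intermediate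
8 | ethyl [2,5-bis(methoxymethoxy)-4-(3-methylbut-2-en-1-yl)phenyl]acetate | CCOC(=O)Cc1cc(OCOC)c(CC=C(C)C)cc1OCOC | intermediate
9 | [2,5-bis(methoxymethoxy)-4-(3-methylbut-2-en-1-yl)phenyl]acetic acid | CC(C)=CCc1cc(OCOC)c(CC(=O)O)cc1OCOC | intermediate
10 | methyl 3-chloro-2-hydroxypropanoate (racemic) | COC(=O)C(O)CCl | starting material
11 | methyl 2-({[2,5-bis(methoxymethoxy)-4-(3-methylbut-2-en-1-yl)phenyl]acetyl}oxy)-3-chloropropanoate (racemic) | COC(=O)C(CCl)OC(=O)Cc1cc(OCOC)c(CC=C(C)C)cc1OCOC | intermediate
12 | methyl 2-({[2,5-bis(methoxymethoxy)-4-(3-methylbut-2-en-1-yl)phenyl]acetyl}oxy)prop-2-enoate | C=C(OC(=O)Cc1cc(OCOC)c(CC=C(C)C)cc1OCOC)C(=O)OC | intermediate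
13 | 4-bromophenol | Oc1ccc(Br)cc1 | starting material
14 | 4-bromo-2-(3-methylbut-2-en-1-yl)phenol | CC(C)=CCc1cc(Br)ccc1O | intermediate
15 | [4-bromo-2-(3-methylbut-2-en-1-yl)phenoxy](tert-butyl)dimethylsilane | CC(C)=CCc1cc(Br)ccc1O[Si](C)(C)C(C)(C)C | intermediate
16 | (3S)-3-{[5-bromo-2-(tert-butyldimethylsilyloxy)phenyl]methyl}-2,2-dimethyloxirane | CC1(C)O[C@H]1Cc1cc(Br)ccc1O[Si](C)(C)C(C)(C)C | intermediate
17 | 4-bromo-2-{[(2S)-3,3-dimethyloxiran-2-yl]methyl}phenol | CC1(C)O[C@H]1Cc1cc(Br)ccc1O | intermediate
18 | 2-[(2R)-5-bromo-2,3-dihydro-1-benzofuran-2-yl]propan-2-ol | Brc1ccc2c(c1)C[C@H](C(C)(C)O)O2 | intermediate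
19 | methyl (2Z)-2-({[2,5-bis(methoxymethoxy)-4-(3-methylbut-2-en-1-yl)phenyl]acetyl}oxy)-3-[(2R)-2-(2-hydroxypropan-2-yl)-2,3-dihydro-1-benzofuran-5-yl]prop-2-enoate | COC(=O)/C(OC(=O)Cc1cc(OCOC)c(CC=C(C)C)cc1OCOC)=C/c1ccc2c(c1)C[C@H](C(C)(C)O)O2 | intermediate
20 | (5Z)-3-[2,5-bis(methoxymethoxy)-4-(3-methylbut-2-en-1-yl)phenyl]-4-hydroxy-5-({(2R)-2-(2-hydroxypropan-2-yl)-2,3-dihydro-1-benzofuran-5-yl}methylidene)furan-2(5H)-one | CC(C)=CCc1cc(OCOC)c(C2=C(O)/C(=C/c3ccc4c(c3)C[C@H](C(C)(C)O)O4)OC2=O)cc1OCOC | intermediate
21 | (5Z)-3-[2,5-dihydroxy-4-(3-methylbut-2-en-1-yl)phenyl]-4-hydroxy-5-({(2R)-2-(2-hydroxypropan-2-yl)-2,3-dihydro-1-benzofuran-5-yl}methylidene)furan-2(5H)-one | CC(C)=CCc1cc(O)c(C2=C(O)/C(=C/c3ccc4c(c3)C[C@H](C(C)(C)O)O4)OC2=O)cc1O | target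

Total step count: 10.
Longest linear sequence: 6 steps (1, 2, 3, 4, 9, 10; the branch 5, 6, 7, 8, 9, 10 is equally long).

Steps most likely to fail

1. Step 9.
- What may go wrong: Oxidative addition of the electron-rich bromide may be slow. The captodative acrylate may oligomerise or lose its arylacetyl group by acyl transfer at the coupling temperature. The alkene geometry may erode. The salts of the coupling stage may disturb the enolate chemistry.
- Fallback: This makes the same bond by the same coupling type, but on a small robust alkene, and delivers the remaining ring atoms afterwards. It sets out from 18.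
  - Compound 18 is coupled with purchased methyl 2-acetoxyacrylate (Pd(OAc)2, P(o-tol)3, Et3N, MeCN, 80 °C) to give methyl (2Z)-2-acetoxy-3-[(2R)-2-(2-hydroxypropan-2-yl)-2,3-dihydro-1-benzofuran-5-yl]prop-2-enoate F1.
  - K2CO3 in MeOH at 0 °C removes the acetyl group and should give the enol form of the arylpyruvate, methyl (2Z)-2-hydroxy-3-[(2R)-2-(2-hydroxypropan-2-yl)-2,3-dihydro-1-benzofuran-5-yl]prop-2-enoate F2.
  - Selective O-acylation of the enol with acid 9 (EDC·HCl, DMAP, CH2Cl2), which leaves the hindered tertiary alcohol alone, comes back to the route at 19. Compound 19 is now isolated and purified, then closed to 20 with LiHMDS in a separate flask.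

2. Step 4.
- What may go wrong: The dehydrochlorination may be slow or incomplete. The amine or DMAP may trigger oligomerisation of the freshly formed acrylate. Ring closure may begin prematurely.
- Fallback: This builds the alkene by olefination instead of elimination. It sets out from 9.
  - Acid 9 is esterified (EDC·HCl, DMAP, CH2Cl2) with methyl 2-(dimethoxyphosphoryl)-2-hydroxyacetate to give methyl 2-({[2,5-bis(methoxymethoxy)-4-(3-methylbut-2-en-1-yl)phenyl]acetyl}oxy)-2-(dimethoxyphosphoryl)acetate F3.
  - Horner–Wadsworth–Emmons methylenation with paraformaldehyde under Masamune–Roush conditions (LiCl, iPr2NEt, MeCN, rt) comes back to the route at 12.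

3. Step 10.
- What may go wrong: Acid may cyclise the o-prenylphenol onto the alkene, ionise the tertiary alcohol or methylate the tetronic acid. The liberated hydroquinone may be oxidised by air.
- Fallback: This replaces acidolysis by a protecting-group exchange under weakly basic conditions. It sets out from 20.
  - Compound 20 is treated with TMSOTf and 2,2'-bipyridyl (CH2Cl2, 0 °C to rt). This converts aryl MOM ethers into aryl silyl ethers and silylates the two free hydroxy groups.
  - The product is (5Z)-3-[4-(3-methylbut-2-en-1-yl)-2,5-bis(trimethylsilyloxy)phenyl]-4-(trimethylsilyloxy)-5-({(2R)-2-[2-(trimethylsilyloxy)propan-2-yl]-2,3-dihydro-1-benzofuran-5-yl}methylidene)furan-2(5H)-one F4.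
  - Hydrolysis of all four labile silyl groups in H2O–MeOH with a trace of citric acid under argon comes back to the route at 21.

Further compounds
F1 | step 9 | methyl (2Z)-2-acetoxy-3-[(2R)-2-(2-hydroxypropan-2-yl)-2,3-dihydro-1-benzofuran-5-yl]prop-2-enoate | COC(=O)/C(OC(C)=O)=C/c1ccc2c(c1)C[C@H](C(C)(C)O)O2
F2 | step 9 | methyl (2Z)-2-hydroxy-3-[(2R)-2-(2-hydroxypropan-2-yl)-2,3-dihydro-1-benzofuran-5-yl]prop-2-enoate | COC(=O)/C(O)=C/c1ccc2c(c1)C[C@H](C(C)(C)O)O2
F3 | step 4 | methyl 2-({[2,5-bis(methoxymethoxy)-4-(3-methylbut-2-en-1-yl)phenyl]acetyl}oxy)-2-(dimethoxyphosphoryl)acetate | COC(=O)C(OC(=O)Cc1cc(OCOC)c(CC=C(C)C)cc1OCOC)P(=O)(OC)OC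
F4 | step 10 | (5Z)-3-[4-(3-methylbut-2-en-1-yl)-2,5-bis(trimethylsilyloxy)phenyl]-4-(trimethylsilyloxy)-5-({(2R)-2-[2-(trimethylsilyloxy)propan-2-yl]-2,3-dihydro-1-benzofuran-5-yl}methylidene)furan-2(5H)-one | CC(C)=CCc1cc(O[Si](C)(C)C)c(C2=C(O[Si](C)(C)C)/C(=C/c3ccc4c(c3)C[C@H](C(C)(C)O[Si](C)(C)C)O4)OC2=O)cc1O[Si](C)(C)C
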